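The 2H-pyran ring (O1, C2, C3, C4, C4a, C8a) is cut at C2–C3 and C4–C4a, which excises C3=C4 as acetylene and leaves an aryloxyisobutyric acid on O1. The key step is a decarboxylative radical (4+2) annulation: the tertiary α-aryloxy radical at C2 adds to acetylene, and the vinyl radical closes on arene carbon C4a, so the chromene forms in one operation. It exploits the oxygen-bearing gem-dimethyl C2 as a stabilised radical site and the electron-rich CH C4a of the phloroglucinol-type ring; a free chelated 5-OH beside a MOM ether at O7 steers closure to C4a. Methylation of O5 and MOM removal finish the route.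

Key step: step 5

Remark: chromene numbering (O1, C2, C3, C4, C4a, C5 to C8, C8a) is used for the target and for the corresponding atoms of its precursors.

Step 1
Reactants: 1 phloroglucinol (benzene-1,3,5-triol); 2 (4-methoxyphenyl)acetonitrile
Product: 4 2-(4-methoxyphenyl)-1-(2,4,6-trihydroxyphenyl)ethan-1-one, via ketiminium chloride 3 (not isolated)
Conditions: ZnCl2, HCl (g), Et2O, 0 °C; then H2O, reflux
Reagents that add atoms: water, O
Why: Houben–Hoesch acylation: the HCl/ZnCl2-activated nitrile attacks the very nucleophilic phloroglucinol ring once (the ketiminium salt is deactivated towards a second acylation), and hydrolysis should give the aryl benzyl ketone.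

Step 2
Reactants: 4 2-(4-methoxyphenyl)-1-(2,4,6-trihydroxyphenyl)ethan-1-one; 5 ethyl 2-bromo-2-methylpropanoate
Product: 6 ethyl 2-{3,5-dihydroxy-4-[(4-methoxyphenyl)acetyl]phenoxy}-2-methylpropanoate
Conditions: K2CO3 (1.2 equiv), DMF, 60 °C
Reagents that add atoms: none
Why: Williamson-type O-alkylation with a tertiary α-bromo ester (the fibrate ether synthesis) should take place at the para OH, the most acidic and the only one not hydrogen-bonded to the ketone.

Step 3
Reactants: 6 ethyl 2-{3,5-dihydroxy-4-[(4-methoxyphenyl)acetyl]phenoxy}-2-methylpropanoate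
Product: 7 ethyl 2-{3-hydroxy-5-(methoxymethoxy)-4-[(4-methoxyphenyl)acetyl]phenoxy}-2-methylpropanoate
Conditions: MOMCl (1.1 equiv), i-Pr2NEt, CH2Cl2, 0 °C to rt
Reagents that add atoms: chloromethyl methyl ether (MOMCl), COCCl
Why: The two ortho OH groups are equivalent, and once one is etherified the other is locked in the hydrogen bond to the C=O and resists further alkylation, so the mono-MOM ether should form.

Step 4
Reactants: 7 ethyl 2-{3-hydroxy-5-(methoxymethoxy)-4-[(4-methoxyphenyl)acetyl]phenoxy}-2-methylpropanoate
Product: 8 2-{3-hydroxy-5-(methoxymethoxy)-4-[(4-methoxyphenyl)acetyl]phenoxy}-2-methylpropanoic acid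
Conditions: LiOH·H2O, THF/H2O, rt; then 1 M HCl to pH 3 at 0 °C
Reagents that add atoms: lithium hydroxide, [Li+].[OH-]
Why: Saponification (BAc2) of the ethyl ester should leave the MOM acetal, the aryl ethers and the ketone untouched under base, and the cold, brief acidification spares the MOM ether.

Step 5
Reactants: 8 2-{3-hydroxy-5-(methoxymethoxy)-4-[(4-methoxyphenyl)acetyl]phenoxy}-2-methylpropanoic acid; 9 acetylene
Product: 11 1-[5-hydroxy-7-(methoxymethoxy)-2,2-dimethyl-2H-chromen-6-yl]-2-(4-methoxyphenyl)ethan-1-one, via N-acyloxyphthalimide ester 10 (not isolated)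
Conditions: N-hydroxyphthalimide, DIC, DMAP (cat.), CH2Cl2, rt; then fac-Ir(ppy)3 (1 mol %; ppy = 2-phenylpyridinate), acetylene (1 atm), MeCN, blue LEDs (450 nm), rt
Reagents that add atoms: none
Why: Proposed new method: single-electron reduction of the N-acyloxyphthalimide 10 by photoexcited fac-Ir(ppy)3 releases CO2 and the tertiary α-aryloxy radical at C2, which adds to acetylene (C2–C3) to give a σ-vinyl radical that attacks the arene at C4a (C4–C4a); the cyclohexadienyl radical is then oxidised by the tetravalent iridium complex and loses a proton to phthalimide anion, so the cycle is redox-neutral. The closest known reactions are the photoredox (4+2) radical annulation of aryloxyacetic N-acyloxyphthalimides with acrylates to chromans and the vinyl-radical closure of aryl propargyl ethers to 2H-chromenes; new here is acetylene as the two-carbon partner, which delivers the C3=C4 double bond directly. The pyran ring closes by 6-endo-trig homolytic aromatic substitution at the ortho carbon, while 5-exo ipso attack at C8a is reversible and unproductive. No stereocentre is formed. The step needs regioselectivity between the two ortho CH positions: C4a lies beside the small, carbonyl-chelated 5-OH, whereas C8 is shielded by the in-plane CH2 of the MOM ether on O7, so closure at C4a should be favoured. MeCN is chosen as a poor hydrogen donor so that the vinyl radical cyclises before it is reduced.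

Step 6
Reactants: 11 1-[5-hydroxy-7-(methoxymethoxy)-2,2-dimethyl-2H-chromen-6-yl]-2-(4-methoxyphenyl)ethan-1-one
Product: 12 1-[5-methoxy-7-(methoxymethoxy)-2,2-dimethyl-2H-chromen-6-yl]-2-(4-methoxyphenyl)ethan-1-one
Conditions: MeI, K2CO3, acetone, reflux
Reagents that add atoms: iodomethane (MeI), CI
Why: Williamson O-methylation of the only free phenol; the weak base in acetone should not enolise the deoxybenzoin CH2, so C-methylation is not expected.

Step 7
Reactants: 12 1-[5-methoxy-7-(methoxymethoxy)-2,2-dimethyl-2H-chromen-6-yl]-2-(4-methoxyphenyl)ethan-1-one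
Product: 13 1-(7-hydroxy-5-methoxy-2,2-dimethyl-2H-chromen-6-yl)-2-(4-methoxyphenyl)ethan-1-one
Conditions: 3 M aq. HCl, MeOH, 40 °C
Reagents that add atoms: none
Why: Acid-catalysed acetal exchange should remove the MOM group, helped by the neighbouring carbonyl, while the aryl methyl ethers and the 2,2-dimethylchromene tolerate dilute acid at this temperature.

Compound list
1 | phloroglucinol (benzene-1,3,5-triol) | Oc1cc(O)cc(O)c1 | starting material
2 | (4-methoxyphenyl)acetonitrile | COc1ccc(CC#N)cc1 | starting material
3 | 2-(4-methoxyphenyl)-1-(2,4,6-trihydroxyphenyl)ethan-1-iminium chloride (ketiminium chloride; not isolated) | COc1ccc(CC(=[NH2+])c2c(O)cc(O)cc2O)cc1.[Cl-] | intermediate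
4 | 2-(4-methoxyphenyl)-1-(2,4,6-trihydroxyphenyl)ethan-1-one | COc1ccc(CC(=O)c2c(O)cc(O)cc2O)cc1 | intermediate
5 | ethyl 2-bromo-2-methylpropanoate | CCOC(=O)C(C)(C)Br | starting material
6 | ethyl 2-{3,5-dihydroxy-4-[(4-methoxyphenyl)acetyl]phenoxy}-2-methylpropanoate | CCOC(=O)C(C)(C)Oc1cc(O)c(C(=O)Cc2ccc(OC)cc2)c(O)c1 | intermediate
7 | ethyl 2-{3-hydroxy-5-(methoxymethoxy)-4-[(4-methoxyphenyl)acetyl]phenoxy}-2-methylpropanoate | CCOC(=O)C(C)(C)Oc1cc(O)c(C(=O)Cc2ccc(OC)cc2)c(OCOC)c1 | intermediate
8 | 2-{3-hydroxy-5-(methoxymethoxy)-4-[(4-methoxyphenyl)acetyl]phenoxy}-2-methylpropanoic acid | COCOc1cc(OC(C)(C)C(O)=O)cc(O)c1C(=O)Cc1ccc(OC)cc1 | intermediate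
9 | acetylene | C#C | starting material
10 | 1,3-dioxoisoindolin-2-yl 2-{3-hydroxy-5-(methoxymethoxy)-4-[(4-methoxyphenyl)acetyl]phenoxy}-2-methylpropanoate (N-acyloxyphthalimide ester; not isolated) | COCOc1cc(OC(C)(C)C(=O)ON2C(=O)c3ccccc3C2=O)cc(O)c1C(=O)Cc1ccc(OC)cc1 | intermediate
11 | 1-[5-hydroxy-7-(methoxymethoxy)-2,2-dimethyl-2H-chromen-6-yl]-2-(4-methoxyphenyl)ethan-1-one | COCOc1cc2OC(C)(C)C=Cc2c(O)c1C(=O)Cc1ccc(OC)cc1 | intermediate
12 | 1-[5-methoxy-7-(methoxymethoxy)-2,2-dimethyl-2H-chromen-6-yl]-2-(4-methoxyphenyl)ethan-1-one | COCOc1cc2OC(C)(C)C=Cc2c(OC)c1C(=O)Cc1ccc(OC)cc1 | intermediate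
13 | 1-(7-hydroxy-5-methoxy-2,2-dimethyl-2H-chromen-6-yl)-2-(4-methoxyphenyl)ethan-1-one | COc1ccc(CC(=O)c2c(O)cc3c(c2OC)C=CC(C)(C)O3)cc1 | target

Total step count: 7
Longest linear sequence: 7 steps (1 to 13)

Steps most likely to fail

Step 5. The nucleophilic tertiary radical may add too slowly to unactivated acetylene and be lost by reduction or by oxidation to the oxocarbenium ion, or the vinyl radical may close with poor regioselectivity between C4a and C8. The fallback replaces the annulation by the aromatic propargyl Claisen route and sets out from 4. O-Alkylation of the para OH with 3-chloro-3-methylbut-1-yne (CuCl2·2H2O cat., DBU, MeCN, 0 °C) should give 1-[2,6-dihydroxy-4-(2-methylbut-3-yn-2-yloxy)phenyl]-2-(4-methoxyphenyl)ethan-1-one F1. Mono-protection (MOMCl, i-Pr2NEt, CH2Cl2) should give 1-[2-hydroxy-6-(methoxymethoxy)-4-(2-methylbut-3-yn-2-yloxy)phenyl]-2-(4-methoxyphenyl)ethan-1-one F2. Heating F2 in N,N-diethylaniline at 180 °C should bring about Claisen rearrangement, 1,5-hydrogen shift and oxa-6π electrocyclisation. Closure is expected at the CH beside the chelated OH, where the hydrogen-bonded ketone fixes the ring double bond, so the fallback comes back to the route at 11.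

Step 2. Substitution at the tertiary bromide may be outrun by elimination of HBr to the methacrylate, or more than one OH may be alkylated. The fallback sets out from 4 and uses the Bargellini reaction (acetone, CHCl3, powdered NaOH, 0 °C to rt). Here the phenoxide opens a gem-dichloroepoxide formed in the flask, which should give 2-{3,5-dihydroxy-4-[(4-methoxyphenyl)acetyl]phenoxy}-2-methylpropanoic acid F3. Selective alkylation of the carboxylate (EtI, KHCO3, DMF, rt) brings it back to the route at 6.

Step 6. O-Methylation of the hindered, hydrogen-bonded 5-OH may stall, and forcing it with stronger base may lead to C-methylation through the deoxybenzoin enolate. The fallback is a Mitsunobu etherification of 11 (MeOH, PPh3, DIAD, THF, rt). It activates methanol instead of deprotonating the substrate, leads straight from 11 to 12 and makes no new compound (F0).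

Further compounds
F1 | step 5 | 1-[2,6-dihydroxy-4-(2-methylbut-3-yn-2-yloxy)phenyl]-2-(4-methoxyphenyl)ethan-1-one | COc1ccc(CC(=O)c2c(O)cc(OC(C)(C)C#C)cc2O)cc1
F2 | step 5 | 1-[2-hydroxy-6-(methoxymethoxy)-4-(2-methylbut-3-yn-2-yloxy)phenyl]-2-(4-methoxyphenyl)ethan-1-one | COCOc1cc(OC(C)(C)C#C)cc(O)c1C(=O)Cc1ccc(OC)cc1
F3 | step 2 | 2-{3,5-dihydroxy-4-[(4-methoxyphenyl)acetyl]phenoxy}-2-methylpropanoic acid | COc1ccc(CC(=O)c2c(O)cc(OC(C)(C)C(O)=O)cc2O)cc1
F0 | step 6 | none | none
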